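**Retrosynthetic overview**

1. Target 28 ⇐ triacetate 27 ⇐ triol 26 (hydroxyl-directed reduction sets C7) ⇐ enone 24 (oxidative 1,3-transposition) ⇐ union at C9–C11 of bicyclic enone 15 with the side-chain organolithium 22.
2. 15 ⇐ ene-dione 12 (α-face hydride sets 6β-O) ⇐ 2α-acetyl diketone 10 (Baeyer–Villiger with retention; C2 set by equilibration).
3. Key disconnection: ring A by a one-flask [3+3] annulation of 6-methylcarvone 3 with 3-(bromomethyl)but-3-en-2-one 6. C1–C10 forms by SN2′ enolate alkylation anti to the C5 isopropenyl group, then C3–C4 by metal-hydride hydrogen-atom transfer (MHAT) and 6-endo radical closure. Ring B is bought as (R)-carvone; ring A is the only ring formed.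
4. Enabling feature: C4 (gem-dimethyl) and C10 (quaternary, methyl) both hang on C5 of ring B and are bridged by the oxygenated three-carbon unit C1–C2–C3. With the C8 methyl, ring B plus C4 is the p-menthane skeleton, so C10 is the α′-carbon and C4 the isopropenyl carbon of carvone, and the purchased C5 stereocentre adjoins both reacting atoms.
5. Side-chain iodide 21 comes from a Negishi carboalumination of a butynyl silyl ether, which sets the 13E alkene.

Key step: step 4

Remark: labdane numbering is used throughout (C1–C10 decalin, C11–C16 side chain); 3 is used as its C6-epimer mixture, because both epimers give the same dienolate 7.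

**Route**

Step 1
Reactants: 1 (R)-(−)-carvone
Product: 3 (5R,6S)-2,6-dimethyl-5-(prop-1-en-2-yl)cyclohex-2-en-1-one, via lithium dienolate 2 (not isolated)
Conditions: LiN(i-Pr)2, THF, −78 °C; then MeI, −78 → 0 °C
Reagents that add atoms: iodomethane, CI
Why: Kinetic α′-deprotonation of the enone and methylation of the cross-conjugated dienolate (enolate alkylation); the methyl should enter mainly anti to the isopropenyl group, but this centre is planarised again in step 4.

Step 2
Reactants: 4 methyl vinyl ketone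
Product: 5 3-(hydroxymethyl)but-3-en-2-one
Conditions: 37 % aq. CH2O, 1,4-diazabicyclo[2.2.2]octane (cat.), THF, 23 °C
Reagents that add atoms: formaldehyde, C=O
Why: Morita–Baylis–Hillman reaction; the amine adds to the enone, the zwitterionic enolate captures formaldehyde, and β-elimination releases the catalyst.

Step 3
Reactants: 5 3-(hydroxymethyl)but-3-en-2-one
Product: 6 3-(bromomethyl)but-3-en-2-one
Conditions: PBr3, Et2O, 0 °C; used at once
Reagents that add atoms: phosphorus tribromide, BrP(Br)Br
Why: Conversion of a primary allylic alcohol into the bromide with PBr3; SN2 and SN2′ displacement give the same product.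

Step 4
Reactants: 3 (5R,6S)-2,6-dimethyl-5-(prop-1-en-2-yl)cyclohex-2-en-1-one; 6 3-(bromomethyl)but-3-en-2-one
Product: 9 2-acetyl-4,4,8,10β-tetramethyl-5α-decal-7-en-9-one (C2 epimers), via lithium dienolate 7 (not isolated), via SN2′ adduct 8 (not isolated)
Conditions: LiN(i-Pr)2, THF, −78 °C; then 6 (0.95 equiv), −78 → −20 °C; then AcOH (to neutrality), EtOH, Fe(acac)3, PhSiH3, 60 °C
Reagents that add atoms: none
Why: Kinetic deprotonation of 3 gives the cross-conjugated lithium dienolate 7, whose C10 adds to the methylene terminus of 6 with loss of bromide (SN2′ addition–elimination, the normal course of enolates with 2-(halomethyl) enones) and so forms C1–C10 in trienedione 8; after neutralisation, the iron hydride made from Fe(acac)3 and PhSiH3 transfers a hydrogen atom to the terminal carbon of the isopropenyl group, and the tertiary C4 radical adds to the unsubstituted β-carbon C3 of the α-methylene ketone (Giese addition), forming C3–C4 and the gem-dimethyl carbon, before the α-keto radical is reduced to an iron enolate and protonated by ethanol. The closest known reaction types are the stereoselective second alkylation of 6-alkylcarvone enolates and iron-hydride-initiated (MHAT) intramolecular radical conjugate additions of isopropenyl groups to enones, here run in one flask. Ring A is the only ring closed, in 6-endo-trig mode. The C10 stereocentre is set in the alkylation by the purchased C5 centre, the electrophile entering the dienolate face anti to the isopropenyl group so that C1 and C4 are trans on ring B and the radical closure can only give the trans-fused decalin (5α-H, 10β-CH3); C2 forms as an epimer mixture that step 5 corrects. The step needs hydrogen-atom transfer to the isopropenyl alkene in preference to the two enones, and 6-endo in preference to 5-exo closure. The first is secured by the electron-rich 1,1-disubstituted donor alkene and by keeping 6 as the limiting reagent, the second by radical polarity and by the fully substituted α-carbon of the acceptor.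

Step 5
Reactants: 9 2-acetyl-4,4,8,10β-tetramethyl-5α-decal-7-en-9-one (C2 epimers)
Product: 10 2α-acetyl-4,4,8,10β-tetramethyl-5α-decal-7-en-9-one
Conditions: K2CO3, MeOH, 23 °C
Reagents that add atoms: none
Why: Thermodynamic epimerisation through the enolate of the methyl ketone; the acetyl group should settle equatorial (2α), away from the syn-axial 4β- and 10β-methyl groups, so C2 is set by the ring A chair.

Step 6
Reactants: 10 2α-acetyl-4,4,8,10β-tetramethyl-5α-decal-7-en-9-one
Product: 11 2α-acetoxy-4,4,8,10β-tetramethyl-5α-decal-7-en-9-one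
Conditions: m-CPBA, Na2HPO4, CH2Cl2, 23 → 40 °C
Reagents that add atoms: 3-chloroperoxybenzoic acid, OOC(=O)c1cccc(Cl)c1
Why: Baeyer–Villiger oxidation; the secondary C2 migrates in preference to methyl and with retention, giving the 2α-acetate, while the conjugated neopentyl C9 ketone and its electron-poor alkene should not react.

Step 7
Reactants: 11 2α-acetoxy-4,4,8,10β-tetramethyl-5α-decal-7-en-9-one
Product: 12 2α-acetoxy-4,4,8,10β-tetramethyl-5α-decal-7-ene-6,9-dione
Conditions: Pd(OH)2/C (cat.), t-BuOOH, K2CO3, CH2Cl2, 4 → 23 °C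
Reagents that add atoms: tert-butyl hydroperoxide, CC(C)(C)OO
Why: Palladium-mediated tert-butylperoxy-radical allylic oxidation of the γ-methylene of an enone to the ene-1,4-dione; C6 is the only allylic methylene and C10 is quaternary, so neither a second site nor aromatisation is available.

Step 8
Reactants: 12 2α-acetoxy-4,4,8,10β-tetramethyl-5α-decal-7-ene-6,9-dione
Product: 14 2α,6β-dihydroxy-4,4,8,10β-tetramethyl-5α-decal-7-en-9-one, via hydroxy acetate 13 (not isolated)
Conditions: NaBH4, CeCl3·7H2O, MeOH, −78 °C; then K2CO3, 0 °C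
Reagents that add atoms: none
Why: Luche 1,2-reduction of the less hindered C6 carbonyl (C9 is flanked by quaternary C10 and the C8 methyl), with hydride entering from the α-face because the β-face is blocked by the syn-axial 10β- and 4β-methyl groups, giving the axial 6β-alcohol; mild methanolysis then removes the C2 acetate.

Step 9
Reactants: 14 2α,6β-dihydroxy-4,4,8,10β-tetramethyl-5α-decal-7-en-9-one
Product: 15 2α,6β-bis(triethylsilyloxy)-4,4,8,10β-tetramethyl-5α-decal-7-en-9-one
Conditions: Et3SiOTf, 2,6-lutidine, CH2Cl2, 0 °C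
Reagents that add atoms: triethylsilyl trifluoromethanesulfonate, CC[Si](CC)(CC)OS(=O)(=O)C(F)(F)F
Why: Silylation with a silyl triflate, which is reactive enough for the hindered axial 6β-hydroxyl; both hydroxyls are masked for the organolithium and chromium steps.

Step 10
Reactants: 16 4-(tert-butyldimethylsilyloxy)but-1-yne
Product: 18 (E)-5-(tert-butyldimethylsilyloxy)-3-methylpent-2-en-1-ol, via alkenylalane 17 (not isolated)
Conditions: Me3Al, Cp2ZrCl2 (cat.), CH2Cl2, 0 → 23 °C; then (CH2O)n, 0 → 23 °C; aq. work-up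
Reagents that add atoms: trimethylaluminium, C[Al](C)C; formaldehyde (as paraformaldehyde), C=O
Why: Negishi carboalumination; zirconium-catalysed syn addition of methyl (internal carbon) and aluminium (terminal carbon), then C–C bond formation with formaldehyde with retention, fixes the E trisubstituted alkene.

Step 11
Reactants: 18 (E)-5-(tert-butyldimethylsilyloxy)-3-methylpent-2-en-1-ol
Product: 19 (E)-1-(tert-butyldiphenylsilyloxy)-5-(tert-butyldimethylsilyloxy)-3-methylpent-2-ene
Conditions: t-BuPh2SiCl, imidazole, CH2Cl2, 23 °C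
Reagents that add atoms: tert-butyl(chloro)diphenylsilane, CC(C)(C)[Si](Cl)(c1ccccc1)c1ccccc1
Why: Standard silylation of a primary allylic alcohol; this ether is chosen to survive organolithium, chromium and mild acid.

Step 12
Reactants: 19 (E)-1-(tert-butyldiphenylsilyloxy)-5-(tert-butyldimethylsilyloxy)-3-methylpent-2-ene
Product: 20 (E)-5-(tert-butyldiphenylsilyloxy)-3-methylpent-3-en-1-ol
Conditions: pyridinium p-toluenesulfonate (cat.), MeOH, 23 °C
Reagents that add atoms: none
Why: Acid-catalysed methanolysis removes the primary tert-butyldimethylsilyl ether selectively; the bulkier diphenylsilyl ether is far more acid-stable.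

Step 13
Reactants: 20 (E)-5-(tert-butyldiphenylsilyloxy)-3-methylpent-3-en-1-ol
Product: 21 (E)-tert-butyl[(5-iodo-3-methylpent-2-en-1-yl)oxy]diphenylsilane
Conditions: I2, PPh3, imidazole, CH2Cl2, 0 °C
Reagents that add atoms: iodine, II
Why: Appel-type iodination by SN2 displacement of the oxyphosphonium at a primary carbon; the alkene geometry is not touched.

Step 14
Reactants: 21 (E)-tert-butyl[(5-iodo-3-methylpent-2-en-1-yl)oxy]diphenylsilane; 15 2α,6β-bis(triethylsilyloxy)-4,4,8,10β-tetramethyl-5α-decal-7-en-9-one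
Product: 23 15-(tert-butyldiphenylsilyloxy)-2α,6β-bis(triethylsilyloxy)labda-7,13E-dien-9-ol, via organolithium 22 (not isolated)
Conditions: 21, t-BuLi (2 equiv), Et2O/pentane, −78 °C; then 15, −78 → −20 °C
Reagents that add atoms: none
Why: Iodine–lithium exchange and 1,2-addition of the primary alkyllithium to the non-enolisable C9 ketone, expected from the α-face anti to the 10β-methyl group; the carbinol configuration is erased in step 15.

Step 15
Reactants: 23 15-(tert-butyldiphenylsilyloxy)-2α,6β-bis(triethylsilyloxy)labda-7,13E-dien-9-ol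
Product: 24 15-(tert-butyldiphenylsilyloxy)-2α,6β-bis(triethylsilyloxy)labda-8,13E-dien-7-one
Conditions: pyridinium chlorochromate ([C5H5NH][CrO3Cl]), NaOAc, CH2Cl2, 23 °C
Reagents that add atoms: pyridinium chlorochromate, [O-][Cr](=O)(=O)Cl.c1cc[nH+]cc1
Why: Dauben–Babler oxidative 1,3-transposition; the chromate ester of the tertiary allylic alcohol undergoes a [3,3] shift to C7 and is oxidised there, which places the tetrasubstituted C8=C9 alkene and the C7 carbonyl.

Step 16
Reactants: 24 15-(tert-butyldiphenylsilyloxy)-2α,6β-bis(triethylsilyloxy)labda-8,13E-dien-7-one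
Product: 25 15-(tert-butyldiphenylsilyloxy)-2α,6β-dihydroxylabda-8,13E-dien-7-one
Conditions: HF·pyridine, pyridine, THF, 0 °C
Reagents that add atoms: none
Why: Fluoride cleavage of the two secondary triethylsilyl ethers, which should be much faster than loss of the primary diphenylsilyl ether; non-basic conditions protect the C6 centre α to the ketone.

Step 17
Reactants: 25 15-(tert-butyldiphenylsilyloxy)-2α,6β-dihydroxylabda-8,13E-dien-7-one
Product: 26 15-(tert-butyldiphenylsilyloxy)labda-8,13E-diene-2α,6β,7α-triol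
Conditions: Me4NBH(OAc)3, AcOH/MeCN, −20 °C
Reagents that add atoms: none
Why: Evans–Saksena-type hydroxyl-directed reduction; the axial 6β-hydroxyl binds the triacetoxyborohydride and delivers hydride to the β-face of the C7 carbonyl, which should give the 7α-alcohol trans to the 6β-oxygen.

Step 18
Reactants: 26 15-(tert-butyldiphenylsilyloxy)labda-8,13E-diene-2α,6β,7α-triol
Product: 27 15-(tert-butyldiphenylsilyloxy)labda-8,13E-diene-2α,6β,7α-triyl triacetate
Conditions: Ac2O, 4-(dimethylamino)pyridine, pyridine, 40 °C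
Reagents that add atoms: acetic anhydride, CC(=O)OC(C)=O
Why: Nucleophile-catalysed acylation of the three secondary alcohols; warming is planned for the hindered axial 6β-hydroxyl.

Step 19
Reactants: 27 15-(tert-butyldiphenylsilyloxy)labda-8,13E-diene-2α,6β,7α-triyl triacetate
Product: 28 2α,6β,7α-triacetoxylabda-8,13E-dien-15-ol (target)
Conditions: n-Bu4NF, AcOH, THF, 23 °C
Reagents that add atoms: none
Why: Fluoride desilylation of the primary allylic silyl ether; buffering with acetic acid should prevent acetate cleavage or migration.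

**Compound list**

1 | (R)-(−)-carvone | CC(=C)[C@H]1CC(=O)C(C)=CC1 | starting material
2 | lithium dienolate of 1 | CC(=C)[C@@H]1CC=C(C)C(O[Li])=C1 | intermediate
3 | (5R,6S)-2,6-dimethyl-5-(prop-1-en-2-yl)cyclohex-2-en-1-one (trans-6-methylcarvone) | CC(=C)[C@H]1[C@H](C)C(=O)C(C)=CC1 | intermediate
4 | methyl vinyl ketone | CC(=O)C=C | starting material
5 | 3-(hydroxymethyl)but-3-en-2-one | CC(=O)C(=C)CO | intermediate
6 | 3-(bromomethyl)but-3-en-2-one | CC(=O)C(=C)CBr | intermediate
7 | lithium dienolate of 3 | CC(=C)[C@@H]1CC=C(C)C(O[Li])=C1C | intermediate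
8 | (5S,6S)-2,6-dimethyl-6-(2-methylidene-3-oxobutyl)-5-(prop-1-en-2-yl)cyclohex-2-en-1-one | CC(=C)[C@H]1[C@](C)(CC(=C)C(C)=O)C(=O)C(C)=CC1 | intermediate
9 | 2-acetyl-4,4,8,10β-tetramethyl-5α-decal-7-en-9-one, trans-fused, C2 epimers | CC(=O)C1CC(C)(C)[C@@H]2CC=C(C)C(=O)[C@@]2(C)C1 | intermediate
10 | 2α-acetyl-4,4,8,10β-tetramethyl-5α-decal-7-en-9-one | CC(=O)[C@H]1CC(C)(C)[C@@H]2CC=C(C)C(=O)[C@@]2(C)C1 | intermediate
11 | 2α-acetoxy-4,4,8,10β-tetramethyl-5α-decal-7-en-9-one | CC(=O)O[C@H]1CC(C)(C)[C@@H]2CC=C(C)C(=O)[C@@]2(C)C1 | intermediate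
12 | 2α-acetoxy-4,4,8,10β-tetramethyl-5α-decal-7-ene-6,9-dione | CC(=O)O[C@H]1CC(C)(C)[C@@H]2C(=O)C=C(C)C(=O)[C@@]2(C)C1 | intermediate
13 | 2α-acetoxy-6β-hydroxy-4,4,8,10β-tetramethyl-5α-decal-7-en-9-one | CC(=O)O[C@H]1CC(C)(C)[C@@H]2[C@H](O)C=C(C)C(=O)[C@@]2(C)C1 | intermediate
14 | 2α,6β-dihydroxy-4,4,8,10β-tetramethyl-5α-decal-7-en-9-one | O[C@H]1CC(C)(C)[C@@H]2[C@H](O)C=C(C)C(=O)[C@@]2(C)C1 | intermediate
15 | 2α,6β-bis(triethylsilyloxy)-4,4,8,10β-tetramethyl-5α-decal-7-en-9-one | CC[Si](CC)(CC)O[C@H]1CC(C)(C)[C@@H]2[C@H](O[Si](CC)(CC)CC)C=C(C)C(=O)[C@@]2(C)C1 | intermediate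
16 | 4-(tert-butyldimethylsilyloxy)but-1-yne | C#CCCO[Si](C)(C)C(C)(C)C | starting material
17 | (E)-[4-(tert-butyldimethylsilyloxy)-2-methylbut-1-enyl]dimethylalane | C[Al](C)/C=C(\C)CCO[Si](C)(C)C(C)(C)C | intermediate
18 | (E)-5-(tert-butyldimethylsilyloxy)-3-methylpent-2-en-1-ol | CC(C)(C)[Si](C)(C)OCC/C(C)=C/CO | intermediate
19 | (E)-1-(tert-butyldiphenylsilyloxy)-5-(tert-butyldimethylsilyloxy)-3-methylpent-2-ene | CC(C)(C)[Si](C)(C)OCC/C(C)=C/CO[Si](c1ccccc1)(c1ccccc1)C(C)(C)C | intermediate
20 | (E)-5-(tert-butyldiphenylsilyloxy)-3-methylpent-3-en-1-ol | OCC/C(C)=C/CO[Si](c1ccccc1)(c1ccccc1)C(C)(C)C | intermediate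
21 | (E)-tert-butyl[(5-iodo-3-methylpent-2-en-1-yl)oxy]diphenylsilane | ICC/C(C)=C/CO[Si](c1ccccc1)(c1ccccc1)C(C)(C)C | intermediate
22 | (E)-[5-(tert-butyldiphenylsilyloxy)-3-methylpent-3-enyl]lithium | [Li]CC/C(C)=C/CO[Si](c1ccccc1)(c1ccccc1)C(C)(C)C | intermediate
23 | 15-(tert-butyldiphenylsilyloxy)-2α,6β-bis(triethylsilyloxy)labda-7,13E-dien-9-ol (9β-OH expected) | CC[Si](CC)(CC)O[C@H]1CC(C)(C)[C@@H]2[C@H](O[Si](CC)(CC)CC)C=C(C)[C@@](O)(CC/C(C)=C/CO[Si](c3ccccc3)(c3ccccc3)C(C)(C)C)[C@@]2(C)C1 | intermediate
24 | 15-(tert-butyldiphenylsilyloxy)-2α,6β-bis(triethylsilyloxy)labda-8,13E-dien-7-one | CC[Si](CC)(CC)O[C@H]1CC(C)(C)[C@@H]2[C@H](O[Si](CC)(CC)CC)C(=O)C(C)=C(CC/C(C)=C/CO[Si](c3ccccc3)(c3ccccc3)C(C)(C)C)[C@@]2(C)C1 | intermediate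
25 | 15-(tert-butyldiphenylsilyloxy)-2α,6β-dihydroxylabda-8,13E-dien-7-one | O[C@H]1CC(C)(C)[C@@H]2[C@H](O)C(=O)C(C)=C(CC/C(C)=C/CO[Si](c3ccccc3)(c3ccccc3)C(C)(C)C)[C@@]2(C)C1 | intermediate
26 | 15-(tert-butyldiphenylsilyloxy)labda-8,13E-diene-2α,6β,7α-triol | O[C@H]1CC(C)(C)[C@@H]2[C@H](O)[C@@H](O)C(C)=C(CC/C(C)=C/CO[Si](c3ccccc3)(c3ccccc3)C(C)(C)C)[C@@]2(C)C1 | intermediate
27 | 15-(tert-butyldiphenylsilyloxy)labda-8,13E-diene-2α,6β,7α-triyl triacetate | CC(=O)O[C@H]1CC(C)(C)[C@@H]2[C@H](OC(C)=O)[C@@H](OC(C)=O)C(C)=C(CC/C(C)=C/CO[Si](c3ccccc3)(c3ccccc3)C(C)(C)C)[C@@]2(C)C1 | intermediate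
28 | 2α,6β,7α-triacetoxylabda-8,13E-dien-15-ol | CC(=O)O[C@H]1CC(C)(C)[C@@H]2[C@H](OC(C)=O)[C@@H](OC(C)=O)C(C)=C(CC/C(C)=C/CO)[C@@]2(C)C1 | target

**Step count and risks**

Total step count: 19. Longest linear sequence: 14 steps (steps 2–9 and 14–19, from methyl vinyl ketone 4 to target 28).

Steps most likely to fail:

1. Step 4. The iron hydride may reduce the α-methylene ketone of 8 before it reaches the isopropenyl group, or residual base may oligomerise 8, so that ring closure stalls. Loss of facial control in the alkylation would lead into the cis-fused series. The fallback closes ring A by a cation instead of a radical; it sets out from 3 and returns at 11. The enolate of 3 is alkylated with 2,3-dichloropropene (same anti approach) to give the 2-chloroallyl ketone F1. A Lansbury chloro-olefin annulation in 90 % HCO2H at 60 °C follows: the isopropenyl group is protonated, the chloroalkene terminus attacks the C4 cation, and the α-chloro cation is hydrolysed, giving the trans-fused 2,9-dione F2. NaBH4 at −78 °C reduces only the unhindered C2 ketone, from the open α-face, to the axial 2β-alcohol F3. Mitsunobu inversion with PPh3, diisopropyl azodicarboxylate and AcOH then gives 11.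

2. Step 7. Hydrogen abstraction at the hindered C6 methylene may be slow or unselective, over-oxidation may occur, and C5 may epimerise once it is α to the new ketone. The fallback uses polar oxidation of a dienol ether; it sets out from 11 and returns at 12. TBSOTf/Et3N converts 11, which has no α′-hydrogen, into the linear silyl dienol ether F4. m-CPBA epoxidises its terminal C6=C7 bond, and collapse of the epoxide gives the 6-hydroxy enone F5 (6α expected; the configuration is irrelevant). MnO2 oxidises this allylic alcohol to 12.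

3. Step 17. Facial selectivity may be poor if intramolecular hydride delivery does not outrun external attack on the hindered tetrasubstituted enone, and enediol tautomerisation of the free α-ketol 25 may scramble C6. The fallback uses inversion instead of delivery and avoids the free ketol; it sets out from 24 and returns at 27. NaBH4/CeCl3·7H2O reduces 24 by external attack anti to the axial 6β-silyloxy group, giving the 7β-alcohol F6. Mitsunobu reaction with PPh3, diisopropyl azodicarboxylate and AcOH inverts the allylic carbon to give the 7α-acetate F7. HF·pyridine removes both triethylsilyl groups to give the 2α,6β-diol F8, and Ac2O/4-(dimethylamino)pyridine completes 27.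

**Further compounds**

F1 | step 4 | (5S,6S)-6-(2-chloroprop-2-en-1-yl)-2,6-dimethyl-5-(prop-1-en-2-yl)cyclohex-2-en-1-one | CC(=C)[C@H]1[C@](C)(CC(Cl)=C)C(=O)C(C)=CC1
F2 | step 4 | 4,4,8,10β-tetramethyl-5α-decal-7-ene-2,9-dione | O=C1CC(C)(C)[C@@H]2CC=C(C)C(=O)[C@@]2(C)C1
F3 | step 4 | 2β-hydroxy-4,4,8,10β-tetramethyl-5α-decal-7-en-9-one | O[C@@H]1CC(C)(C)[C@@H]2CC=C(C)C(=O)[C@@]2(C)C1
F4 | step 7 | 2α-acetoxy-9-(tert-butyldimethylsilyloxy)-4,4,8,10β-tetramethyl-5α-decala-6,8-diene | CC(=O)O[C@H]1CC(C)(C)[C@@H]2C=CC(C)=C(O[Si](C)(C)C(C)(C)C)[C@@]2(C)C1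
F5 | step 7 | 2α-acetoxy-6α-hydroxy-4,4,8,10β-tetramethyl-5α-decal-7-en-9-one | CC(=O)O[C@H]1CC(C)(C)[C@@H]2[C@@H](O)C=C(C)C(=O)[C@@]2(C)C1
F6 | step 17 | 15-(tert-butyldiphenylsilyloxy)-2α,6β-bis(triethylsilyloxy)labda-8,13E-dien-7β-ol | CC[Si](CC)(CC)O[C@H]1CC(C)(C)[C@@H]2[C@H](O[Si](CC)(CC)CC)[C@H](O)C(C)=C(CC/C(C)=C/CO[Si](c3ccccc3)(c3ccccc3)C(C)(C)C)[C@@]2(C)C1
F7 | step 17 | 15-(tert-butyldiphenylsilyloxy)-2α,6β-bis(triethylsilyloxy)labda-8,13E-dien-7α-yl acetate | CC[Si](CC)(CC)O[C@H]1CC(C)(C)[C@@H]2[C@H](O[Si](CC)(CC)CC)[C@@H](OC(C)=O)C(C)=C(CC/C(C)=C/CO[Si](c3ccccc3)(c3ccccc3)C(C)(C)C)[C@@]2(C)C1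
F8 | step 17 | 15-(tert-butyldiphenylsilyloxy)-2α,6β-dihydroxylabda-8,13E-dien-7α-yl acetate | O[C@H]1CC(C)(C)[C@@H]2[C@H](O)[C@@H](OC(C)=O)C(C)=C(CC/C(C)=C/CO[Si](c3ccccc3)(c3ccccc3)C(C)(C)C)[C@@]2(C)C1
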